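**Retrosynthetic overview**
Labels: C7 is the dioxane CH bearing the syringyl ring, C8 the dioxane CH bearing C9H2OH, O3'/O4' the ring oxygens on C7/C8, and C1'–C6' the catechol ring. The strategy rests on that ring: it carries O3' and O4' on neighbouring carbons and its only carbon substituent at C1', para to O4'.
25 ⇐ 24 (loss of both silyl groups) ⇐ aldehyde 22 (Wittig, C1'–CH=CH–CHO) ⇐ methyl ester 20 (i-Bu2AlH, then MnO2).
20 ⇐ silyl ketene acetal 16 (C3'=C4') + methyl coumalate 17: bonds C3'–C2' and C4'–C5' by inverse-demand [4+2], then loss of CO2 and silanol.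
16 ⇐ trans-dioxanone 14 ⇐ ethyl alkoxyacetate 12 (C7–O ether by carbenoid O–H insertion, lactone closed on C8–OH) ⇐ syn-glycolate aldol adduct 8 of silylated syringaldehyde 2, which sets C7 and C8 with no later inversion.
Ring order: syringyl ring (bought) → dioxanone ring (step 7) → catechol ring (step 9).

Key step: step 9

Remark: Ar* stands for 3,5-dimethoxy-4-(triisopropylsilyloxy)phenyl; compounds 1, 3, 4, 11, 17 and 23 are taken as commercially available.

**Route**

Step 1
Reactants: 1 syringaldehyde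
Product: 2 3,5-dimethoxy-4-(triisopropylsilyloxy)benzaldehyde
Conditions: TIPSCl, imidazole, DMF, 25 °C
Reagents that add atoms: TIPSCl, CC(C)[Si](Cl)(C(C)C)C(C)C
Why: Imidazole-mediated O-silylation of the phenol; the bulky silyl group on the 2,6-dimethoxyphenol should last through every later step until fluoride is used.

Step 2
Reactants: 3 (R)-4-benzyloxazolidin-2-one; 4 benzyloxyacetyl chloride
Product: 6 (R)-4-benzyl-3-(benzyloxyacetyl)oxazolidin-2-one, via lithium oxazolidinide 5 (not isolated)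
Conditions: n-BuLi, THF, −78 °C; then 4, −78 → 0 °C
Reagents that add atoms: none
Why: N-acylation of the lithiated Evans auxiliary with an acid chloride, the standard way to a glycolate imide.

Step 3
Reactants: 6 (R)-4-benzyl-3-(benzyloxyacetyl)oxazolidin-2-one; 2 3,5-dimethoxy-4-(triisopropylsilyloxy)benzaldehyde
Product: 8 (R)-4-benzyl-3-[(2R,3S)-2-(benzyloxy)-3-Ar*-3-hydroxypropanoyl]oxazolidin-2-one, via Z-dibutylboron enolate 7 (not isolated)
Conditions: Bu2BOTf, Et3N, CH2Cl2, −78 → 0 °C; then 2, −78 → 0 °C; pH 7 buffer, MeOH, H2O2, 0 °C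
Reagents that add atoms: none
Why: Evans boron aldol reaction, in which the Z-enolate reacts through a chair Zimmerman–Traxler transition state on the face away from the benzyl group of the (R)-auxiliary, so that C8 (R in the imide) and C7 (S) should be set in the syn relationship that becomes the trans-dioxane.

Step 4
Reactants: 8 (R)-4-benzyl-3-[(2R,3S)-2-(benzyloxy)-3-Ar*-3-hydroxypropanoyl]oxazolidin-2-one
Product: 9 (1S,2S)-2-(benzyloxy)-1-Ar*-propane-1,3-diol
Conditions: LiBH4, MeOH (1 equiv), THF, 0 °C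
Reagents that add atoms: none
Why: Reductive cleavage of the N-acyl oxazolidinone gives C9H2OH and returns the auxiliary without touching C7 or C8 (C8 is now named S only because C9 falls in CIP rank).

Step 5
Reactants: 9 (1S,2S)-2-(benzyloxy)-1-Ar*-propane-1,3-diol
Product: 10 (1S,2S)-2-(benzyloxy)-3-(tert-butyldimethylsilyloxy)-1-Ar*-propan-1-ol
Conditions: TBSCl, imidazole, CH2Cl2, 0 °C
Reagents that add atoms: TBSCl, CC(C)(C)[Si](C)(C)Cl
Why: Silylation should take the primary C9–OH in preference to the hindered secondary benzylic C7–OH on steric grounds.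

Step 6
Reactants: 10 (1S,2S)-2-(benzyloxy)-3-(tert-butyldimethylsilyloxy)-1-Ar*-propan-1-ol; 11 ethyl diazoacetate
Product: 12 ethyl [(1S,2S)-2-(benzyloxy)-3-(tert-butyldimethylsilyloxy)-1-Ar*-propoxy]acetate
Conditions: 11 (slow addition), Rh2(OAc)4 (cat.), CH2Cl2, 25 °C
Reagents that add atoms: none
Why: Rh2(OAc)4-catalysed carbenoid O–H insertion into the only free hydroxyl forms the C7–O–CH2 ether under neutral conditions, so no alkoxide is formed that could move the C9 silyl group, and C7 keeps its configuration.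

Step 7
Reactants: 12 ethyl [(1S,2S)-2-(benzyloxy)-3-(tert-butyldimethylsilyloxy)-1-Ar*-propoxy]acetate
Product: 14 (5S,6S)-5-Ar*-6-[(tert-butyldimethylsilyloxy)methyl]-1,4-dioxan-2-one, via hydroxy ester 13 (not isolated)
Conditions: H2 (1 atm), Pd/C, EtOAc, 25 °C; filter; then PPTS (cat.), 5 Å MS, PhMe, 80 °C
Reagents that add atoms: none
Why: Hydrogenolysis of the primary benzyl ether frees C8–OH, which should close the six-membered lactone on the α-alkoxy ester by acid-catalysed transesterification with retention at C7 and C8, leaving aryl and silyloxymethyl trans.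

Step 8
Reactants: 14 (5S,6S)-5-Ar*-6-[(tert-butyldimethylsilyloxy)methyl]-1,4-dioxan-2-one
Product: 16 (2S,3S)-2-Ar*-5-(tert-butyldimethylsilyloxy)-3-[(tert-butyldimethylsilyloxy)methyl]-2,3-dihydro-1,4-dioxine, via potassium enolate 15 (not isolated)
Conditions: TBSCl, KN(SiMe3)2 (added last), THF–DMPU, −78 → 0 °C; pentane, filtration under argon; used crude
Reagents that add atoms: TBSCl, CC(C)(C)[Si](C)(C)Cl
Why: Kinetic deprotonation of the lactone α-CH2 (C3') with in situ O-silylation gives the cyclic silyl ketene acetal, as for the 1,4-dioxan-2-ones used in Ireland–Claisen chemistry, and the internal quench keeps the enolate from fragmenting.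

Step 9
Reactants: 16 (2S,3S)-2-Ar*-5-(tert-butyldimethylsilyloxy)-3-[(tert-butyldimethylsilyloxy)methyl]-2,3-dihydro-1,4-dioxine; 17 methyl coumalate
Product: 20 methyl (2S,3S)-3-Ar*-2-[(tert-butyldimethylsilyloxy)methyl]-2,3-dihydro-1,4-benzodioxine-6-carboxylate, via bridged lactone cycloadduct 18 (not isolated), via dihydroarene 19 (not isolated)
Conditions: 17 (1.5 equiv), PhMe, 25 → 110 °C, sealed tube; then DBU, 25 °C
Reagents that add atoms: none
Why: The electron-rich trioxygenated alkene 16 and the electron-poor 2-pyrone 17 should combine in an inverse-electron-demand, probably asynchronous [4+2] cycloaddition in which the CH terminus C3' bonds to C6 of the pyrone and the acetal carbon C4' to C3, giving bridged lactone 18; cycloreversion then expels CO2 to give dihydroarene 19, and 1,2-elimination of tert-butyldimethylsilanol across C3'–C4' aromatises it to 20. The closest known reaction type is the benzannulation of alkyl coumalates with ketene acetals, enol ethers and 1,1,2-trialkoxyethylenes to para-substituted benzoates. The catechol ring is closed by intermolecular [4+2] cycloaddition followed by retro-[4+2] loss of CO2 and elimination, four of its carbons coming from 17 and two (C3', C4') from the dioxanone. No stereocentre is created, because the sp3 centres of 18 and 19 vanish on aromatisation and C7 and C8 lie outside the reacting π-system and keep the configuration set in step 3. The step needs the regiochemistry that places the ester para to O4', which the polarisation of the ketene acetal (two oxygens on C4', one on C3') matched to the electrophilic C6 of the coumalate should secure, and it needs loss of silanol instead of cleavage of the ring bond C4'–O4', which the better leaving-group ability of the silanolate and the exclusion of acid (which would protonate the more basic ring ether oxygen) should favour.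

Step 10
Reactants: 20 methyl (2S,3S)-3-Ar*-2-[(tert-butyldimethylsilyloxy)methyl]-2,3-dihydro-1,4-benzodioxine-6-carboxylate
Product: 21 [(2S,3S)-3-Ar*-2-[(tert-butyldimethylsilyloxy)methyl]-2,3-dihydro-1,4-benzodioxin-6-yl]methanol
Conditions: i-Bu2AlH, CH2Cl2, −78 °C; Rochelle salt
Reagents that add atoms: none
Why: Hydride reduction of the aryl methyl ester to the benzylic alcohol, to which the silyl ethers and the benzodioxane are inert.

Step 11
Reactants: 21 [(2S,3S)-3-Ar*-2-[(tert-butyldimethylsilyloxy)methyl]-2,3-dihydro-1,4-benzodioxin-6-yl]methanol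
Product: 22 (2S,3S)-3-Ar*-2-[(tert-butyldimethylsilyloxy)methyl]-2,3-dihydro-1,4-benzodioxine-6-carbaldehyde
Conditions: MnO2, CH2Cl2, 25 °C
Reagents that add atoms: none
Why: MnO2 oxidises benzylic alcohols selectively to aldehydes without over-oxidation.

Step 12
Reactants: 22 (2S,3S)-3-Ar*-2-[(tert-butyldimethylsilyloxy)methyl]-2,3-dihydro-1,4-benzodioxine-6-carbaldehyde; 23 (triphenylphosphoranylidene)acetaldehyde
Product: 24 (E)-3-[(2S,3S)-3-Ar*-2-[(tert-butyldimethylsilyloxy)methyl]-2,3-dihydro-1,4-benzodioxin-6-yl]prop-2-enal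
Conditions: 23 (1.3 equiv), PhMe, 80 °C
Reagents that add atoms: none
Why: Wittig reaction of a stabilised formylmethylene ylide should give the E-enal, and a small excess of ylide at moderate temperature limits a second homologation.

Step 13
Reactants: 24 (E)-3-[(2S,3S)-3-Ar*-2-[(tert-butyldimethylsilyloxy)methyl]-2,3-dihydro-1,4-benzodioxin-6-yl]prop-2-enal
Product: 25 (E)-3-[(2S,3S)-3-(4-hydroxy-3,5-dimethoxyphenyl)-2-(hydroxymethyl)-2,3-dihydro-1,4-benzodioxin-6-yl]prop-2-enal
Conditions: Bu4NF, AcOH, THF, 0 → 25 °C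
Reagents that add atoms: none
Why: Fluoride cleaves the aryl triisopropylsilyl ether and the primary tert-butyldimethylsilyl ether, while acetic acid buffers the phenoxide and alkoxide so that the enal is not exposed to base.

**Compound list**
1 | syringaldehyde (4-hydroxy-3,5-dimethoxybenzaldehyde) | COc1cc(C=O)cc(OC)c1O | starting material
2 | 3,5-dimethoxy-4-(triisopropylsilyloxy)benzaldehyde | COc1cc(C=O)cc(OC)c1O[Si](C(C)C)(C(C)C)C(C)C | intermediate
3 | (R)-4-benzyloxazolidin-2-one | O=C1N[C@H](Cc2ccccc2)CO1 | starting material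
4 | benzyloxyacetyl chloride | O=C(Cl)COCc1ccccc1 | starting material
5 | lithium (R)-4-benzyl-2-oxooxazolidin-3-ide | [Li+].O=C1[N-][C@H](Cc2ccccc2)CO1 | intermediate
6 | (R)-4-benzyl-3-(benzyloxyacetyl)oxazolidin-2-one | O=C(COCc1ccccc1)N1[C@H](Cc2ccccc2)COC1=O | intermediate
7 | Z-dibutylboron enolate of 6 | CCCCB(CCCC)O/C(=C\OCc1ccccc1)N1[C@H](Cc2ccccc2)COC1=O | intermediate
8 | (R)-4-benzyl-3-[(2R,3S)-2-(benzyloxy)-3-Ar*-3-hydroxypropanoyl]oxazolidin-2-one | COc1cc([C@H](O)[C@@H](OCc2ccccc2)C(=O)N2[C@H](Cc3ccccc3)COC2=O)cc(OC)c1O[Si](C(C)C)(C(C)C)C(C)C | intermediate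
9 | (1S,2S)-2-(benzyloxy)-1-Ar*-propane-1,3-diol | COc1cc([C@H](O)[C@@H](OCc2ccccc2)CO)cc(OC)c1O[Si](C(C)C)(C(C)C)C(C)C | intermediate
10 | (1S,2S)-2-(benzyloxy)-3-(tert-butyldimethylsilyloxy)-1-Ar*-propan-1-ol | COc1cc([C@H](O)[C@@H](OCc2ccccc2)CO[Si](C)(C)C(C)(C)C)cc(OC)c1O[Si](C(C)C)(C(C)C)C(C)C | intermediate
11 | ethyl diazoacetate | CCOC(=O)C=[N+]=[N-] | starting material
12 | ethyl [(1S,2S)-2-(benzyloxy)-3-(tert-butyldimethylsilyloxy)-1-Ar*-propoxy]acetate | COc1cc([C@H](OCC(=O)OCC)[C@@H](OCc2ccccc2)CO[Si](C)(C)C(C)(C)C)cc(OC)c1O[Si](C(C)C)(C(C)C)C(C)C | intermediate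
13 | ethyl [(1S,2S)-3-(tert-butyldimethylsilyloxy)-2-hydroxy-1-Ar*-propoxy]acetate | COc1cc([C@H](OCC(=O)OCC)[C@@H](O)CO[Si](C)(C)C(C)(C)C)cc(OC)c1O[Si](C(C)C)(C(C)C)C(C)C | intermediate
14 | (5S,6S)-5-Ar*-6-[(tert-butyldimethylsilyloxy)methyl]-1,4-dioxan-2-one (trans) | COc1cc([C@@H]2OCC(=O)O[C@H]2CO[Si](C)(C)C(C)(C)C)cc(OC)c1O[Si](C(C)C)(C(C)C)C(C)C | intermediate
15 | potassium enolate of 14 | COc1cc([C@@H]2OC=C([O-])O[C@H]2CO[Si](C)(C)C(C)(C)C)cc(OC)c1O[Si](C(C)C)(C(C)C)C(C)C.[K+] | intermediate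
16 | (2S,3S)-2-Ar*-5-(tert-butyldimethylsilyloxy)-3-[(tert-butyldimethylsilyloxy)methyl]-2,3-dihydro-1,4-dioxine (silyl ketene acetal of 14) | COc1cc([C@@H]2OC=C(O[Si](C)(C)C(C)(C)C)O[C@H]2CO[Si](C)(C)C(C)(C)C)cc(OC)c1O[Si](C(C)C)(C(C)C)C(C)C | intermediate
17 | methyl coumalate (methyl 2-oxo-2H-pyran-5-carboxylate) | COC(=O)C1=COC(=O)C=C1 | starting material
18 | bridged lactone cycloadduct (2-oxabicyclo[2.2.2]oct-5-en-3-one with the dioxane fused at C3'–C4'; new centres undefined) | COC(=O)C1=CC2C(=O)OC1C1O[C@@H](c3cc(OC)c(O[Si](C(C)C)(C(C)C)C(C)C)c(OC)c3)[C@H](CO[Si](C)(C)C(C)(C)C)OC12O[Si](C)(C)C(C)(C)C | intermediate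
19 | dihydroarene (cyclohexa-1,3-diene with sp3 C3' and C4'; new centres undefined) | COC(=O)C1=CC2O[C@@H](c3cc(OC)c(O[Si](C(C)C)(C(C)C)C(C)C)c(OC)c3)[C@H](CO[Si](C)(C)C(C)(C)C)OC2(O[Si](C)(C)C(C)(C)C)C=C1 | intermediate
20 | methyl (2S,3S)-3-Ar*-2-[(tert-butyldimethylsilyloxy)methyl]-2,3-dihydro-1,4-benzodioxine-6-carboxylate | COc1cc([C@@H]2Oc3cc(C(=O)OC)ccc3O[C@H]2CO[Si](C)(C)C(C)(C)C)cc(OC)c1O[Si](C(C)C)(C(C)C)C(C)C | intermediate
21 | [(2S,3S)-3-Ar*-2-[(tert-butyldimethylsilyloxy)methyl]-2,3-dihydro-1,4-benzodioxin-6-yl]methanol | COc1cc([C@@H]2Oc3cc(CO)ccc3O[C@H]2CO[Si](C)(C)C(C)(C)C)cc(OC)c1O[Si](C(C)C)(C(C)C)C(C)C | intermediate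
22 | (2S,3S)-3-Ar*-2-[(tert-butyldimethylsilyloxy)methyl]-2,3-dihydro-1,4-benzodioxine-6-carbaldehyde | COc1cc([C@@H]2Oc3cc(C=O)ccc3O[C@H]2CO[Si](C)(C)C(C)(C)C)cc(OC)c1O[Si](C(C)C)(C(C)C)C(C)C | intermediate
23 | (triphenylphosphoranylidene)acetaldehyde | O=CC=P(c1ccccc1)(c1ccccc1)c1ccccc1 | starting material
24 | (E)-3-[(2S,3S)-3-Ar*-2-[(tert-butyldimethylsilyloxy)methyl]-2,3-dihydro-1,4-benzodioxin-6-yl]prop-2-enal | COc1cc([C@@H]2Oc3cc(/C=C/C=O)ccc3O[C@H]2CO[Si](C)(C)C(C)(C)C)cc(OC)c1O[Si](C(C)C)(C(C)C)C(C)C | intermediate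
25 | (E)-3-[(2S,3S)-3-(4-hydroxy-3,5-dimethoxyphenyl)-2-(hydroxymethyl)-2,3-dihydro-1,4-benzodioxin-6-yl]prop-2-enal (CNP0211211.1) | COc1cc([C@@H]2Oc3cc(/C=C/C=O)ccc3O[C@H]2CO)cc(OC)c1O | target

**Step count**
Total: 13 steps. Longest linear sequence: 12 steps (steps 1 and 3–13, from syringaldehyde 1); step 2 is a one-step side branch.

**Steps most likely to fail**

1. Step 9 (key step). The ketene acetal may add to C6 of the pyrone as a Mukaiyama–Michael donor and transfer silicon without closing the second C–C bond. Moisture may return it to the lactone. The dihydroarene may aromatise by cleaving the ring bond C4'–O4' instead of losing silanol. The fallback uses known chemistry, sets out from 2 and 3 and comes back at 20: the catechol ring is brought in preformed and the O3'–C3' aryl ether is closed last. Lithiated 3 and bromoacetyl bromide give (R)-4-benzyl-3-(bromoacetyl)oxazolidin-2-one F1. F1 alkylates methyl 3-bromo-4-hydroxybenzoate (K2CO3, acetone) at the phenol oxygen that becomes O4', giving the aryloxyacetyl imide F2. The Bu2BOTf/Et3N syn-aldol of F2 with 2 gives adduct F3, with C7 and C8 set as in 8. NaBH4 in THF–H2O removes the auxiliary and leaves the benzoate, giving diol F4. TBSCl/imidazole gives the primary silyl ether F5. Pd(OAc)2, 2-(di-tert-butylphosphino)-1,1'-binaphthyl and Cs2CO3 in PhMe at 70 °C then close the O3'–C3' bond by intramolecular aryl etherification with retention at C7, giving 20.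

2. Step 8. The potassium enolate may fragment to an alkoxyketene and the C8 alkoxide before it is silylated, silicon may go to carbon, or the ketene acetal may hydrolyse during isolation. The fallback sets out from 14 and comes back at 16 and forms no metal enolate: 14 is enolised by TBSOTf/Et3N in Et2O at 0 °C (amine-mediated soft enolisation of the α-alkoxy lactone). The triethylammonium triflate layer is separated under argon and the solution of 16 is carried into step 9 after exchange of solvent, without chromatography.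

3. Step 6. Dimerisation of the carbenoid may outrun insertion into the hindered benzylic C7–OH, or the carbenoid may be diverted to an oxonium ylide at the benzyl ether oxygen. The fallback sets out from 10 and comes back at 14 and replaces carbene transfer by Williamson etherification. The sodium alkoxide of 10 (NaH, THF, 0 °C, where alkylation should be faster than silyl migration) is alkylated with sodium bromoacetate to give the alkoxyacetic acid F6. Hydrogenolysis (H2, Pd/C, EtOAc) gives the hydroxy acid F7, and EDC·HCl/DMAP in CH2Cl2 closes the lactone to 14.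

**Further compounds**
F1 | step 9 | (R)-4-benzyl-3-(bromoacetyl)oxazolidin-2-one | O=C(CBr)N1[C@H](Cc2ccccc2)COC1=O
F2 | step 9 | methyl 4-{2-[(R)-4-benzyl-2-oxooxazolidin-3-yl]-2-oxoethoxy}-3-bromobenzoate | COC(=O)c1ccc(OCC(=O)N2[C@H](Cc3ccccc3)COC2=O)c(Br)c1
F3 | step 9 | methyl 4-{[(2R,3S)-1-[(R)-4-benzyl-2-oxooxazolidin-3-yl]-3-Ar*-3-hydroxy-1-oxopropan-2-yl]oxy}-3-bromobenzoate | COc1cc([C@H](O)[C@@H](Oc2ccc(C(=O)OC)cc2Br)C(=O)N2[C@H](Cc3ccccc3)COC2=O)cc(OC)c1O[Si](C(C)C)(C(C)C)C(C)C
F4 | step 9 | methyl 3-bromo-4-{[(1S,2S)-1-Ar*-1,3-dihydroxypropan-2-yl]oxy}benzoate | COc1cc([C@H](O)[C@@H](Oc2ccc(C(=O)OC)cc2Br)CO)cc(OC)c1O[Si](C(C)C)(C(C)C)C(C)C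
F5 | step 9 | methyl 3-bromo-4-{[(1S,2S)-3-(tert-butyldimethylsilyloxy)-1-Ar*-1-hydroxypropan-2-yl]oxy}benzoate | COc1cc([C@H](O)[C@@H](Oc2ccc(C(=O)OC)cc2Br)CO[Si](C)(C)C(C)(C)C)cc(OC)c1O[Si](C(C)C)(C(C)C)C(C)C
F0 | step 8 | none | none
F6 | step 6 | [(1S,2S)-2-(benzyloxy)-3-(tert-butyldimethylsilyloxy)-1-Ar*-propoxy]acetic acid | COc1cc([C@H](OCC(=O)O)[C@@H](OCc2ccccc2)CO[Si](C)(C)C(C)(C)C)cc(OC)c1O[Si](C(C)C)(C(C)C)C(C)C
F7 | step 6 | [(1S,2S)-3-(tert-butyldimethylsilyloxy)-2-hydroxy-1-Ar*-propoxy]acetic acid | COc1cc([C@H](OCC(=O)O)[C@@H](O)CO[Si](C)(C)C(C)(C)C)cc(OC)c1O[Si](C(C)C)(C(C)C)C(C)C
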